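**Plan**

- Retrosynthesis: (a) the benzylic CH2 on C3 is taken back to a ketone and the phenol to its benzyl ether; (b) the lactone O1–C2(=O) unit is removed as CO2 by cutting C5–O1 and C2–C3, which leaves C3, C4 and C5 as a trans-1,2-disubstituted cyclopropane (an aryl cyclopropyl ketone); (c) the ketone is cut to a Weinreb amide and an aryl Grignard reagent; (d) the cyclopropane is cut to an allylarene and a diazoacetate.
- Forward: the three-membered ring is made first by catalytic asymmetric cyclopropanation, then the aroyl group is attached. The γ-lactone ring then arises in one operation by formal [3+2] insertion of CO2 into the acyl-activated cyclopropane bond. A final hydrogenolysis removes the ketone oxygen and the benzyl group.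
- Enabling feature: ring carbons C3, C4 and C5 of the oxolan-2-one can be stored as a strained cyclopropane, and the exocyclic benzylic carbon on C3 can be carried as C=O. This polarises the C3–C5 bond, with C5 electrophilic and C3 an enolate carbon.
- Stereochemistry: C4 comes from the ligand-controlled cyclopropanation and is not touched again. C3 is set trans to it under thermodynamic control in the enolisable β-keto lactone.

Key step: step 5

Assumption: the sense of induction of the Cu(I)/(R,R)-tBu-box catalyst with allylarene 3 is taken to parallel that known for styrene (S at the ester-bearing carbon); the mirror-image ligand would be used otherwise.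

**Route**

Step 1
Reactants: 1 4-allyl-2,6-dimethoxyphenol; 2 benzyl bromide
Product: 3 5-allyl-2-(benzyloxy)-1,3-dimethoxybenzene
Conditions: BnBr, K2CO3, DMF, rt to 50 °C
Reagents that add atoms: benzyl bromide, BrCc1ccccc1
Why: Williamson ether synthesis; the phenoxide is O-alkylated and the benzyl group protects the phenol against O–H insertion and alkylation in later steps.

Step 2
Reactants: 3 5-allyl-2-(benzyloxy)-1,3-dimethoxybenzene; 4 ethyl diazoacetate
Product: 5 ethyl (1S,2R)-2-[4-(benzyloxy)-3,5-dimethoxybenzyl]cyclopropane-1-carboxylate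
Conditions: CuOTf·½C6H6 (2 mol %), (R,R)-tBu-box (2.4 mol %), CH2Cl2, rt, 3 in excess (recovered), 4 added slowly by syringe pump; cis isomer removed by chromatography
Reagents that add atoms: ethyl diazoacetate, CCOC(=O)C=[N+]=[N-]
Why: Cu(I)–bis(oxazoline) asymmetric cyclopropanation; the C2-symmetric ligand fixes the face of the copper carbene that is attacked (ester-bearing carbon S), and approach of the alkene with its substituent away from the ester gives the trans isomer, which sets the benzyl-bearing carbon R.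

Step 3
Reactants: 5 ethyl (1S,2R)-2-[4-(benzyloxy)-3,5-dimethoxybenzyl]cyclopropane-1-carboxylate; 6 N,O-dimethylhydroxylamine hydrochloride
Product: 7 (1S,2R)-2-[4-(benzyloxy)-3,5-dimethoxybenzyl]-N-methoxy-N-methylcyclopropane-1-carboxamide
Conditions: MeNH(OMe)·HCl, i-PrMgCl, THF, −20 to 0 °C; cold dilute HCl quench
Reagents that add atoms: N,O-dimethylhydroxylamine hydrochloride, CNOC.Cl
Why: Weinreb amide formation by aminolysis of the ester with the magnesium amide; the cyclopropane α-hydrogen is not removed under these conditions, so both stereocentres are retained.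

Step 4
Reactants: 7 (1S,2R)-2-[4-(benzyloxy)-3,5-dimethoxybenzyl]-N-methoxy-N-methylcyclopropane-1-carboxamide; 8 5-bromo-1,2,3-trimethoxybenzene
Product: 10 {(1S,2R)-2-[4-(benzyloxy)-3,5-dimethoxybenzyl]cyclopropyl}(3,4,5-trimethoxyphenyl)methanone, via arylmagnesium bromide 9 (not isolated)
Conditions: 8, Mg, I2 (cat.), THF, reflux; then 7, THF, 0 °C to rt; 1 M HCl quench
Reagents that add atoms: 5-bromo-1,2,3-trimethoxybenzene, COc1cc(Br)cc(OC)c1OC
Why: Weinreb ketone synthesis; the five-membered magnesium chelate of the tetrahedral adduct survives until work-up, so a single aryl group is added and the ring stereocentres are untouched.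

Step 5
Reactants: 10 {(1S,2R)-2-[4-(benzyloxy)-3,5-dimethoxybenzyl]cyclopropyl}(3,4,5-trimethoxyphenyl)methanone; 11 carbon dioxide
Product: 14 (3S,4R)-4-[4-(benzyloxy)-3,5-dimethoxybenzyl]-3-(3,4,5-trimethoxybenzoyl)oxolan-2-one, via γ-iodo magnesium enolate 12 (not isolated), via γ-iodo β-keto carboxylate 13 (not isolated)
Conditions: MgI2 (1.0 equiv), i-Pr2NEt (0.2 equiv), CO2 (20 bar), THF, 70 °C, pressure vessel; then aq. citric acid
Reagents that add atoms: carbon dioxide, O=C=O
Why: Proposed new method: Mg2+ coordinates the aroyl oxygen of 10 and iodide opens the acceptor-activated cyclopropane by SN2 attack at the unsubstituted ring CH2, cleaving its bond to the acyl-bearing carbon to give enolate 12, which is C-carboxylated by CO2 through a six-membered Mg chelate to carboxylate 13, whose oxygen then displaces the primary iodide and returns MgI2. The closest known reaction types are the halide-catalysed insertion of CO2 into epoxides and aziridines, the MgI2-mediated ring expansion of acyl- and carboxamido-cyclopropanes with imines, and the Mg-mediated C-carboxylation of ketone enolates; their union on an all-carbon three-membered ring is the untested part. The oxolan-2-one ring closes by 5-exo-tet O-alkylation of the carboxylate. C4 takes part in no bond change and keeps its configuration, while the new centre C3 lies between two carbonyl groups and equilibrates via the Mg enolate to the trans isomer under thermodynamic control by the C4 substituent. The step needs iodide attack at the ring CH2 and not at the benzyl-bearing CH (secured by the primary versus β-branched secondary carbon, the absence of a cation-stabilising group there and the mild Lewis acid, which keeps the opening SN2-like) and CO2 capture at carbon ahead of enolate O-alkylation to a dihydrofuran (secured by CO2 pressure and Mg chelation). The amine only shuttles protons, so that any γ-iodo ketone formed by adventitious protonation re-enters the enolate manifold.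

Step 6
Reactants: 14 (3S,4R)-4-[4-(benzyloxy)-3,5-dimethoxybenzyl]-3-(3,4,5-trimethoxybenzoyl)oxolan-2-one
Product: 17 (3R,4R)-4-(4-hydroxy-3,5-dimethoxybenzyl)-3-(3,4,5-trimethoxybenzyl)oxolan-2-one, via debenzylated keto lactone 15 (not isolated), via benzylic alcohol 16 (not isolated)
Conditions: H2 (3 bar), 10% Pd/C, AcOH, HClO4 (cat.), rt
Reagents that add atoms: none
Why: Pd-catalysed hydrogenolysis cleaves the benzyl ether and takes the electron-rich aryl ketone through the benzylic alcohol to CH2 (acid-assisted C–O hydrogenolysis, as precedented for α-(aryl-hydroxymethyl) lactones); C3 stays trans because it equilibrates to that isomer while still flanked by two carbonyls and is configurationally fixed once the ketone is reduced.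

**Compound list**

1 | 4-allyl-2,6-dimethoxyphenol | C=CCc1cc(OC)c(O)c(OC)c1 | starting material
2 | benzyl bromide | BrCc1ccccc1 | starting material
3 | 5-allyl-2-(benzyloxy)-1,3-dimethoxybenzene | C=CCc1cc(OC)c(OCc2ccccc2)c(OC)c1 | intermediate
4 | ethyl diazoacetate | CCOC(=O)C=[N+]=[N-] | starting material
5 | ethyl (1S,2R)-2-[4-(benzyloxy)-3,5-dimethoxybenzyl]cyclopropane-1-carboxylate | CCOC(=O)[C@H]1C[C@@H]1Cc1cc(OC)c(OCc2ccccc2)c(OC)c1 | intermediate
6 | N,O-dimethylhydroxylamine hydrochloride | CNOC.Cl | starting material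
7 | (1S,2R)-2-[4-(benzyloxy)-3,5-dimethoxybenzyl]-N-methoxy-N-methylcyclopropane-1-carboxamide | CON(C)C(=O)[C@H]1C[C@@H]1Cc1cc(OC)c(OCc2ccccc2)c(OC)c1 | intermediate
8 | 5-bromo-1,2,3-trimethoxybenzene | COc1cc(Br)cc(OC)c1OC | starting material
9 | 3,4,5-trimethoxyphenylmagnesium bromide | COc1cc([Mg]Br)cc(OC)c1OC | intermediate
10 | {(1S,2R)-2-[4-(benzyloxy)-3,5-dimethoxybenzyl]cyclopropyl}(3,4,5-trimethoxyphenyl)methanone | O=C(c1cc(OC)c(OC)c(OC)c1)[C@H]1C[C@@H]1Cc1cc(OC)c(OCc2ccccc2)c(OC)c1 | intermediate
11 | carbon dioxide | O=C=O | starting material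
12 | magnesium iodide salt of (1Z,3R)-3-[4-(benzyloxy)-3,5-dimethoxybenzyl]-4-iodo-1-(3,4,5-trimethoxyphenyl)but-1-en-1-olate | [O-]/C(c1cc(OC)c(OC)c(OC)c1)=C\[C@H](CI)Cc1cc(OC)c(OCc2ccccc2)c(OC)c1.[Mg+2].[I-] | intermediate
13 | magnesium iodide salt of (3R)-3-[4-(benzyloxy)-3,5-dimethoxybenzyl]-4-iodo-2-(3,4,5-trimethoxybenzoyl)butanoate (C2 epimers) | [O-]C(=O)C(C(=O)c1cc(OC)c(OC)c(OC)c1)[C@H](CI)Cc1cc(OC)c(OCc2ccccc2)c(OC)c1.[Mg+2].[I-] | intermediate
14 | (3S,4R)-4-[4-(benzyloxy)-3,5-dimethoxybenzyl]-3-(3,4,5-trimethoxybenzoyl)oxolan-2-one | COc1cc(C[C@H]2COC(=O)[C@@H]2C(=O)c2cc(OC)c(OC)c(OC)c2)cc(OC)c1OCc1ccccc1 | intermediate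
15 | (3S,4R)-4-(4-hydroxy-3,5-dimethoxybenzyl)-3-(3,4,5-trimethoxybenzoyl)oxolan-2-one | COc1cc(C[C@H]2COC(=O)[C@@H]2C(=O)c2cc(OC)c(OC)c(OC)c2)cc(OC)c1O | intermediate
16 | (3S,4R)-4-(4-hydroxy-3,5-dimethoxybenzyl)-3-[hydroxy(3,4,5-trimethoxyphenyl)methyl]oxolan-2-one (carbinol epimers) | COc1cc(C[C@H]2COC(=O)[C@@H]2C(O)c2cc(OC)c(OC)c(OC)c2)cc(OC)c1O | intermediate
17 | (3R,4R)-4-(4-hydroxy-3,5-dimethoxybenzyl)-3-(3,4,5-trimethoxybenzyl)oxolan-2-one | COc1cc(C[C@H]2COC(=O)[C@@H]2Cc2cc(OC)c(OC)c(OC)c2)cc(OC)c1O | target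

**Count**

Total steps: 6. Longest linear sequence: 6.

**Steps most likely to fail, with fallbacks**

1. Step 5 (proposed new method). Iodide may attack the benzyl-bearing ring carbon instead of the ring CH2, which would give the regioisomeric lactone and erode the configuration at C4. Enolate O-alkylation to a dihydrofuran may also outrun CO2 capture. The fallback uses known chemistry, sets out from 3 and comes back at 14. [2+2] cycloaddition of 3 with dichloroketene (Cl3CCOCl, Zn–Cu, Et2O) should give 3-[4-(benzyloxy)-3,5-dimethoxybenzyl]-2,2-dichlorocyclobutan-1-one F1. Dechlorination (Zn, AcOH) should give the prochiral 3-[4-(benzyloxy)-3,5-dimethoxybenzyl]cyclobutan-1-one F2. A catalytic asymmetric Baeyer–Villiger oxidation (aqueous H2O2 with a chiral phosphoric acid catalyst, or a Baeyer–Villiger monooxygenase) should desymmetrise F2 to (4R)-4-[4-(benzyloxy)-3,5-dimethoxybenzyl]oxolan-2-one F3. C-acylation of the lithium enolate of F3 (LiHMDS, 2.2 equiv, THF, −78 °C) with 3,4,5-trimethoxybenzoyl chloride, anti to the C4 substituent, should then deliver 14.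

2. Step 2. Carbene transfer to a non-conjugated terminal alkene may proceed with a poor trans/cis ratio and low enantioselectivity, and carbene dimerisation competes. The cis isomer carries the opposite configuration at the benzyl-bearing carbon and would erode the final enantiopurity if not removed. The fallback sets out from 3 and comes back at 7. Cross-metathesis of 3 with methyl acrylate (second-generation Ru–NHC metathesis catalyst, CH2Cl2, 40 °C) should give methyl (2E)-4-[4-(benzyloxy)-3,5-dimethoxyphenyl]but-2-enoate F4. DIBAL-H reduction should give (2E)-4-[4-(benzyloxy)-3,5-dimethoxyphenyl]but-2-en-1-ol F5. Asymmetric Simmons–Smith cyclopropanation (Zn(CH2I)2·DME, (4R,5R)-2-butyl-N,N,N',N'-tetramethyl-1,3,2-dioxaborolane-4,5-dicarboxamide, CH2Cl2) should give {(1S,2R)-2-[4-(benzyloxy)-3,5-dimethoxybenzyl]cyclopropyl}methanol F6. Here the trans geometry follows from the E-alkene and the face from the ligand-bound zinc alkoxide. Oxidation (TEMPO, PhI(OAc)2, MeCN–H2O) should give (1S,2R)-2-[4-(benzyloxy)-3,5-dimethoxybenzyl]cyclopropane-1-carboxylic acid F7. Amide coupling of F7 with 6 (EDC·HCl, HOBt, i-Pr2NEt) should give 7.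

3. Step 6. The reduction may stall at the benzylic alcohol, or acid-induced dehydration to the α-arylidene lactone followed by unselective re-hydrogenation may scramble C3. The fallback avoids cationic intermediates, sets out from 14 and comes back at 17. Dithioketalisation of 14 (ethane-1,2-dithiol, BF3·OEt2, CH2Cl2) should give (3R,4R)-4-[4-(benzyloxy)-3,5-dimethoxybenzyl]-3-[2-(3,4,5-trimethoxyphenyl)-1,3-dithiolan-2-yl]oxolan-2-one F8. Mozingo desulfurisation (Raney nickel, EtOH, reflux) should give (3R,4R)-4-[4-(benzyloxy)-3,5-dimethoxybenzyl]-3-(3,4,5-trimethoxybenzyl)oxolan-2-one F9. Neutral hydrogenolysis of F9 (H2, Pd/C, EtOAc) should give 17.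

**Further compounds**

F1 | step 5 | 3-[4-(benzyloxy)-3,5-dimethoxybenzyl]-2,2-dichlorocyclobutan-1-one (racemic) | O=C1CC(Cc2cc(OC)c(OCc3ccccc3)c(OC)c2)C1(Cl)Cl
F2 | step 5 | 3-[4-(benzyloxy)-3,5-dimethoxybenzyl]cyclobutan-1-one | O=C1CC(Cc2cc(OC)c(OCc3ccccc3)c(OC)c2)C1
F3 | step 5 | (4R)-4-[4-(benzyloxy)-3,5-dimethoxybenzyl]oxolan-2-one | COc1cc(C[C@H]2COC(=O)C2)cc(OC)c1OCc1ccccc1
F4 | step 2 | methyl (2E)-4-[4-(benzyloxy)-3,5-dimethoxyphenyl]but-2-enoate | COC(=O)/C=C/Cc1cc(OC)c(OCc2ccccc2)c(OC)c1
F5 | step 2 | (2E)-4-[4-(benzyloxy)-3,5-dimethoxyphenyl]but-2-en-1-ol | OC/C=C/Cc1cc(OC)c(OCc2ccccc2)c(OC)c1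
F6 | step 2 | {(1S,2R)-2-[4-(benzyloxy)-3,5-dimethoxybenzyl]cyclopropyl}methanol | OC[C@H]1C[C@@H]1Cc1cc(OC)c(OCc2ccccc2)c(OC)c1
F7 | step 2 | (1S,2R)-2-[4-(benzyloxy)-3,5-dimethoxybenzyl]cyclopropane-1-carboxylic acid | OC(=O)[C@H]1C[C@@H]1Cc1cc(OC)c(OCc2ccccc2)c(OC)c1
F8 | step 6 | (3R,4R)-4-[4-(benzyloxy)-3,5-dimethoxybenzyl]-3-[2-(3,4,5-trimethoxyphenyl)-1,3-dithiolan-2-yl]oxolan-2-one | COc1cc(C[C@H]2COC(=O)[C@@H]2C2(SCCS2)c2cc(OC)c(OC)c(OC)c2)cc(OC)c1OCc1ccccc1
F9 | step 6 | (3R,4R)-4-[4-(benzyloxy)-3,5-dimethoxybenzyl]-3-(3,4,5-trimethoxybenzyl)oxolan-2-one | COc1cc(C[C@H]2COC(=O)[C@@H]2Cc2cc(OC)c(OC)c(OC)c2)cc(OC)c1OCc1ccccc1
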